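**Assumption:** Epimedokoreanin B has no stereocentre and no stereogenic double bond, so "single enantiomer" is taken to mean the one achiral structure given. MOMCl, DBU, n-BuLi, H2 and the Ohira–Bestmann reagent are treated as unnumbered reagents.

**Retrosynthetic overview**
1. Target 16 ⇐ flavone 15 by global removal of three MOM groups.
2. 15 ⇐ ynone 13 by one proposed domino step: two aromatic Claisen shifts make both aryl–prenyl C–C bonds, then 6-endo closure forms the pyranone C ring (O1–C2), the only ring made in the route and formed last.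
3. 13 ⇐ B-ring arylacetylene 10 + A-ring aldehyde 5 (acetylide addition, then oxidation).
4. 5 and 10 ⇐ tertiary propargyl etherification of phenols with 3, then Lindlar reduction (plus alkyne homologation for 10).
5. Rings A and B are bought as 2,4,6-trihydroxybenzaldehyde 1 and 3,4-dihydroxybenzaldehyde 6.

**Route**

Step 1
Reactants: 1 2,4,6-trihydroxybenzaldehyde
Product: 2 2-hydroxy-4,6-bis(methoxymethoxy)benzaldehyde
Conditions: MOMCl (2.2 equiv), i-Pr2NEt (2.5 equiv), CH2Cl2, 0 °C → rt
Reagents that add atoms: chloromethyl methyl ether (MOMCl), COCCl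
Why: MOM etherification (Williamson-type O-alkylation) takes the 4-OH and one ortho-OH, while the remaining ortho-OH is hydrogen-bonded to the formyl oxygen and stays free.

Step 2
Reactants: 2 2-hydroxy-4,6-bis(methoxymethoxy)benzaldehyde; 3 3-chloro-3-methylbut-1-yne
Product: 4 2,4-bis(methoxymethoxy)-6-[(2-methylbut-3-yn-2-yl)oxy]benzaldehyde
Conditions: 3 (1.5 equiv), DBU (1.6 equiv), CuCl2·2H2O (1 mol%), MeCN, 0 °C → rt
Reagents that add atoms: none
Why: Copper-catalysed propargylic etherification of a phenoxide with a tertiary propargylic chloride (copper allenylidene pathway) gives the tertiary aryl ether at low temperature without C-alkylation.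

Step 3
Reactants: 4 2,4-bis(methoxymethoxy)-6-[(2-methylbut-3-yn-2-yl)oxy]benzaldehyde
Product: 5 2,4-bis(methoxymethoxy)-6-[(2-methylbut-3-en-2-yl)oxy]benzaldehyde
Conditions: H2 (1 atm), Lindlar catalyst, quinoline, EtOAc, rt; work-up below 40 °C
Reagents that add atoms: none
Why: Lindlar semi-hydrogenation stops at the terminal alkene and leaves the aldehyde, MOM acetals and aryl ether untouched.

Step 4
Reactants: 6 3,4-dihydroxybenzaldehyde; 3 3-chloro-3-methylbut-1-yne
Product: 7 3-hydroxy-4-[(2-methylbut-3-yn-2-yl)oxy]benzaldehyde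
Conditions: 3 (1.1 equiv), DBU (1.05 equiv), CuCl2·2H2O (1 mol%), MeCN, −10 → 0 °C, Ar
Reagents that add atoms: none
Why: Same copper-catalysed propargylic etherification; one equivalent of base ionises only the more acidic 4-OH (para to the formyl group), so the ether forms at O-4.

Step 5
Reactants: 7 3-hydroxy-4-[(2-methylbut-3-yn-2-yl)oxy]benzaldehyde
Product: 8 3-(methoxymethoxy)-4-[(2-methylbut-3-yn-2-yl)oxy]benzaldehyde
Conditions: MOMCl (1.5 equiv), i-Pr2NEt (2 equiv), CH2Cl2, 0 °C → rt
Reagents that add atoms: chloromethyl methyl ether (MOMCl), COCCl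
Why: MOM etherification of the single remaining phenol (Williamson-type O-alkylation).

Step 6
Reactants: 8 3-(methoxymethoxy)-4-[(2-methylbut-3-yn-2-yl)oxy]benzaldehyde
Product: 9 3-(methoxymethoxy)-4-[(2-methylbut-3-en-2-yl)oxy]benzaldehyde
Conditions: H2 (1 atm), Lindlar catalyst, quinoline, EtOAc, rt
Reagents that add atoms: none
Why: Lindlar semi-hydrogenation of the terminal alkyne to the alkene, as in step 3.

Step 7
Reactants: 9 3-(methoxymethoxy)-4-[(2-methylbut-3-en-2-yl)oxy]benzaldehyde
Product: 10 4-ethynyl-2-(methoxymethoxy)-1-[(2-methylbut-3-en-2-yl)oxy]benzene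
Conditions: Ohira–Bestmann reagent (1.3 equiv), K2CO3 (2 equiv), MeOH, 0 °C → rt
Reagents that add atoms: dimethyl (1-diazo-2-oxopropyl)phosphonate (Ohira–Bestmann reagent), COP(=O)(OC)C(=[N+]=[N-])C(C)=O
Why: Ohira–Bestmann (Seyferth–Gilbert) homologation turns the aldehyde into the terminal alkyne under mild basic conditions that spare the tertiary allyl ether and the MOM group.

Step 8
Reactants: 10 4-ethynyl-2-(methoxymethoxy)-1-[(2-methylbut-3-en-2-yl)oxy]benzene; 5 2,4-bis(methoxymethoxy)-6-[(2-methylbut-3-en-2-yl)oxy]benzaldehyde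
Product: 12 1-[2,4-bis(methoxymethoxy)-6-[(2-methylbut-3-en-2-yl)oxy]phenyl]-3-[3-(methoxymethoxy)-4-[(2-methylbut-3-en-2-yl)oxy]phenyl]prop-2-yn-1-ol (racemic carbinol), via lithium arylacetylide 11 (not isolated)
Conditions: 10 (1.1 equiv), n-BuLi (1.05 equiv), THF, −78 °C, 30 min; then 5, −78 → 0 °C; H2O quench; crude product used directly
Reagents that add atoms: none
Why: Deprotonation of the terminal alkyne and 1,2-addition of the lithium acetylide to the non-enolisable aldehyde; the carbinol centre forms racemic and is erased in step 9.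

Step 9
Reactants: 12 1-[2,4-bis(methoxymethoxy)-6-[(2-methylbut-3-en-2-yl)oxy]phenyl]-3-[3-(methoxymethoxy)-4-[(2-methylbut-3-en-2-yl)oxy]phenyl]prop-2-yn-1-ol
Product: 13 1-[2,4-bis(methoxymethoxy)-6-[(2-methylbut-3-en-2-yl)oxy]phenyl]-3-[3-(methoxymethoxy)-4-[(2-methylbut-3-en-2-yl)oxy]phenyl]prop-2-yn-1-one
Conditions: activated MnO2 (15 equiv), CH2Cl2, rt
Reagents that add atoms: none
Why: MnO2 oxidation of a benzylic and propargylic alcohol under neutral conditions, which spares the acid-labile carbinol and ethers and removes the only stereocentre.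

Step 10
Reactants: 13 1-[2,4-bis(methoxymethoxy)-6-[(2-methylbut-3-en-2-yl)oxy]phenyl]-3-[3-(methoxymethoxy)-4-[(2-methylbut-3-en-2-yl)oxy]phenyl]prop-2-yn-1-one
Product: 15 2-[4-hydroxy-3-(methoxymethoxy)-5-(3-methylbut-2-en-1-yl)phenyl]-5,7-bis(methoxymethoxy)-8-(3-methylbut-2-en-1-yl)-4H-chromen-4-one, via bis-phenol ynone 14 (not isolated)
Conditions: degassed o-xylene (0.02 M), 135 °C, 6 h, Ar; then 40 °C, DMAP (20 mol%), 2 h, same flask
Reagents that add atoms: none
Why: Proposed new method: a domino double aromatic Claisen rearrangement/6-endo-dig oxa-Michael annulation of a bis(1,1-dimethylallyl aryl ether) ynone, in which each tertiary allyl ether undergoes a thermal [3,3] shift to its only free ortho carbon (the other ortho position is the acyl-bearing carbon on ring A and the OMOM-bearing carbon on ring B), the allylic transposition delivering linear prenyl groups, and rearomatisation unmasks on ring A exactly the phenol that then adds to the ynone β-carbon under DMAP catalysis to close the pyranone, so the oxygen that carried the allyl unit becomes O1 and the prenyl group can only end up at C8 (no C6 isomer is possible); the heating stage is kept neutral, dilute and free of Lewis or π-acids because activating the ynone before the sigmatropic step would let the ether oxygen attack first and send the allyl group to C3, and dilution suppresses intermolecular phenol addition; the closest known reaction types are the aromatic Claisen rearrangement of aryl 1,1-dimethylallyl ethers to ortho-prenylphenols and the base- or DMAP-catalysed cyclisation of o-hydroxyaryl ynones to flavones, which have not been merged into one isomerisation of an ynone.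

Step 11
Reactants: 15 2-[4-hydroxy-3-(methoxymethoxy)-5-(3-methylbut-2-en-1-yl)phenyl]-5,7-bis(methoxymethoxy)-8-(3-methylbut-2-en-1-yl)-4H-chromen-4-one
Product: 16 Epimedokoreanin B
Conditions: 3 M aq HCl, MeOH, 50 °C, 1–2 h, stopped at full conversion
Reagents that add atoms: none
Why: Acid-catalysed methanolysis of the three MOM acetals (transacetalisation to dimethoxymethane) under the standard conditions used for prenylated flavonoids, mild enough to avoid chroman formation from the ortho-prenyl phenols.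

**Compound list**
1 | 2,4,6-trihydroxybenzaldehyde | O=Cc1c(O)cc(O)cc1O | starting material
2 | 2-hydroxy-4,6-bis(methoxymethoxy)benzaldehyde | O=Cc1c(O)cc(OCOC)cc1OCOC | intermediate
3 | 3-chloro-3-methylbut-1-yne | C#CC(C)(C)Cl | starting material
4 | 2,4-bis(methoxymethoxy)-6-[(2-methylbut-3-yn-2-yl)oxy]benzaldehyde | O=Cc1c(OC(C)(C)C#C)cc(OCOC)cc1OCOC | intermediate
5 | 2,4-bis(methoxymethoxy)-6-[(2-methylbut-3-en-2-yl)oxy]benzaldehyde | O=Cc1c(OC(C)(C)C=C)cc(OCOC)cc1OCOC | intermediate
6 | 3,4-dihydroxybenzaldehyde | O=Cc1ccc(O)c(O)c1 | starting material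
7 | 3-hydroxy-4-[(2-methylbut-3-yn-2-yl)oxy]benzaldehyde | O=Cc1ccc(OC(C)(C)C#C)c(O)c1 | intermediate
8 | 3-(methoxymethoxy)-4-[(2-methylbut-3-yn-2-yl)oxy]benzaldehyde | O=Cc1ccc(OC(C)(C)C#C)c(OCOC)c1 | intermediate
9 | 3-(methoxymethoxy)-4-[(2-methylbut-3-en-2-yl)oxy]benzaldehyde | O=Cc1ccc(OC(C)(C)C=C)c(OCOC)c1 | intermediate
10 | 4-ethynyl-2-(methoxymethoxy)-1-[(2-methylbut-3-en-2-yl)oxy]benzene | C#Cc1ccc(OC(C)(C)C=C)c(OCOC)c1 | intermediate
11 | lithium arylacetylide of 10 (not isolated) | [Li]C#Cc1ccc(OC(C)(C)C=C)c(OCOC)c1 | intermediate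
12 | 1-[2,4-bis(methoxymethoxy)-6-[(2-methylbut-3-en-2-yl)oxy]phenyl]-3-[3-(methoxymethoxy)-4-[(2-methylbut-3-en-2-yl)oxy]phenyl]prop-2-yn-1-ol (racemic) | OC(C#Cc1ccc(OC(C)(C)C=C)c(OCOC)c1)c1c(OC(C)(C)C=C)cc(OCOC)cc1OCOC | intermediate
13 | 1-[2,4-bis(methoxymethoxy)-6-[(2-methylbut-3-en-2-yl)oxy]phenyl]-3-[3-(methoxymethoxy)-4-[(2-methylbut-3-en-2-yl)oxy]phenyl]prop-2-yn-1-one | O=C(C#Cc1ccc(OC(C)(C)C=C)c(OCOC)c1)c1c(OC(C)(C)C=C)cc(OCOC)cc1OCOC | intermediate
14 | 1-[2-hydroxy-4,6-bis(methoxymethoxy)-3-(3-methylbut-2-en-1-yl)phenyl]-3-[4-hydroxy-3-(methoxymethoxy)-5-(3-methylbut-2-en-1-yl)phenyl]prop-2-yn-1-one (bis-phenol ynone, not isolated) | O=C(C#Cc1cc(CC=C(C)C)c(O)c(OCOC)c1)c1c(O)c(CC=C(C)C)c(OCOC)cc1OCOC | intermediate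
15 | 2-[4-hydroxy-3-(methoxymethoxy)-5-(3-methylbut-2-en-1-yl)phenyl]-5,7-bis(methoxymethoxy)-8-(3-methylbut-2-en-1-yl)-4H-chromen-4-one | CC(C)=CCc1cc(-c2cc(=O)c3c(OCOC)cc(OCOC)c(CC=C(C)C)c3o2)cc(OCOC)c1O | intermediate
16 | Epimedokoreanin B, 2-[3,4-dihydroxy-5-(3-methylbut-2-en-1-yl)phenyl]-5,7-dihydroxy-8-(3-methylbut-2-en-1-yl)-4H-chromen-4-one | CC(C)=CCc1cc(-c2cc(=O)c3c(O)cc(O)c(CC=C(C)C)c3o2)cc(O)c1O | target

**Totals**
Total step count: 11. Longest linear sequence: 8 steps (steps 4, 5, 6, 7, 8, 9, 10, 11, from 6 to 16).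

**Three steps most likely to fail, each with one fallback**

Step 10 (proposed domino). The risks are intermolecular addition of the newly formed phenols to the ynone, 5-exo closure to an aurone, and thermal loss of isoprene. The fallback uses known chemistry, sets out from ynone 13 and comes back at 15. The ynone is first masked by conjugate addition of diethylamine (Et2NH, EtOH, rt) to give the enaminone (E)-3-(diethylamino)-1-[2,4-bis(methoxymethoxy)-6-[(2-methylbut-3-en-2-yl)oxy]phenyl]-3-[3-(methoxymethoxy)-4-[(2-methylbut-3-en-2-yl)oxy]phenyl]prop-2-en-1-one F1, which cannot polymerise or close 5-exo. Heating F1 in N,N-diethylaniline at 135 °C performs the two ordinary aromatic Claisen rearrangements to the hydroxy enaminone (E)-3-(diethylamino)-1-[2-hydroxy-4,6-bis(methoxymethoxy)-3-(3-methylbut-2-en-1-yl)phenyl]-3-[4-hydroxy-3-(methoxymethoxy)-5-(3-methylbut-2-en-1-yl)phenyl]prop-2-en-1-one F2. F2 closes to 15 by the known addition–elimination of the ortho-phenol with loss of diethylamine, finished with catalytic AcOH at 60 °C if needed.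

Step 4 (selective mono-etherification of the catechol). The risk is a mixture of 3-O, 4-O and bis-ethers, or copper-catecholate interference. The fallback sets out from 6 and comes back at 8. Selective 4-O-allylation of 6 (allyl bromide, NaHCO3, NaI, DMF, 40 °C) gives 4-(allyloxy)-3-hydroxybenzaldehyde F3. MOM protection (MOMCl, i-Pr2NEt) gives 4-(allyloxy)-3-(methoxymethoxy)benzaldehyde F4. Pd(PPh3)4-catalysed deallylation with morpholine gives 4-hydroxy-3-(methoxymethoxy)benzaldehyde F5. F5 has a single phenol and is etherified with 3 (DBU, CuCl2 cat., MeCN) to give 8 without any selectivity question.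

Step 2 (tertiary propargylation of the hydrogen-bonded, ortho-formyl phenol). The risk is low conversion of the chelated phenol. The fallback sets out from 2 and comes back at 5, bypassing 4 and step 3. 2-Methylbut-3-en-2-ol is converted (n-BuLi, Boc2O, THF) into tert-butyl 2-methylbut-3-en-2-yl carbonate F6. Phenol 2 is then O-allylated with F6 under Pd(PPh3)4 catalysis (THF, 0 °C → rt). In this decarboxylative Tsuji–Trost reaction the phenoxide attacks the more substituted terminus of the π-(1,1-dimethylallyl)palladium complex, which gives the tertiary allyl ether 5 directly.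

**Further compounds**
F1 | step 10 | (E)-3-(diethylamino)-1-[2,4-bis(methoxymethoxy)-6-[(2-methylbut-3-en-2-yl)oxy]phenyl]-3-[3-(methoxymethoxy)-4-[(2-methylbut-3-en-2-yl)oxy]phenyl]prop-2-en-1-one | CCN(CC)/C(c1ccc(OC(C)(C)C=C)c(OCOC)c1)=C/C(=O)c1c(OC(C)(C)C=C)cc(OCOC)cc1OCOC
F2 | step 10 | (E)-3-(diethylamino)-1-[2-hydroxy-4,6-bis(methoxymethoxy)-3-(3-methylbut-2-en-1-yl)phenyl]-3-[4-hydroxy-3-(methoxymethoxy)-5-(3-methylbut-2-en-1-yl)phenyl]prop-2-en-1-one | CCN(CC)/C(c1cc(CC=C(C)C)c(O)c(OCOC)c1)=C/C(=O)c1c(O)c(CC=C(C)C)c(OCOC)cc1OCOC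
F3 | step 4 | 4-(allyloxy)-3-hydroxybenzaldehyde | O=Cc1ccc(OCC=C)c(O)c1
F4 | step 4 | 4-(allyloxy)-3-(methoxymethoxy)benzaldehyde | O=Cc1ccc(OCC=C)c(OCOC)c1
F5 | step 4 | 4-hydroxy-3-(methoxymethoxy)benzaldehyde | O=Cc1ccc(O)c(OCOC)c1
F6 | step 2 | tert-butyl 2-methylbut-3-en-2-yl carbonate | C=CC(C)(C)OC(=O)OC(C)(C)C
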